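(The runs come from a simulation from invented constants; the scatter is artificial.)

A flask as slow as north-east moves so little per hour that its readings look like a straight line, so here you follow the logarithm of what remains instead of the line.

| flask | substrate | partner | free catalyst | temperature | remark | time |
|---|---|---|---|---|---|---|
| north-east | 1 M | 1.41 M | 0.94 mM | 70 °C | run made earlier |  |
| elm | 0.94 M | 0.500 M | 0.94 mM | 90 °C |  | 12 h |
| maple | 0.94 M | 1.41 M | 1.5 mM | 100 °C |  | 12 h |
| cedar | 0.50 M | 1.41 M | 0.94 mM | 70 °C |  | 12 h |
| alder | 0.94 M | 1.41 M | 2.0 mM | 55 °C |  | 12 h |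
| larch | 0.50 M | 1.41 M | 0.94 mM | 90 °C |  | 12 h |
| oak | 0.94 M | 1.41 M | 0.94 mM | 70 °C |  | 12 h |

north-east run (percent of the substrate charged)

| time / h | target / % | substrate / % |
|---|---|---|
| 0.500 | 1.0 | 99.8 |
| 1.00 | 4.2 | 97.2 |
| 2.00 | 6.9 | 91.8 |
| 4.00 | 14.5 | 85.0 |
| 8.00 | 27.0 | 72.6 |

(scatter of a reading: 1 percentage point)

- what was read earlier has a scatter of 1 percentage point, one standard deviation
- the earlier runs do not show what temperature does; that part of a forecast is a guess
- no earlier run changes the charge of free catalyst; that part of a forecast is a guess

- all flasks from highest to lowest amount of target, in percent of the substrate charged, at 12 h (elm / maple / cedar / alder / larch / oak)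
- the same order at 2.5 h (elm / maple / cedar / alder / larch / oak)
- the amount of target, in percent of the substrate charged of the flask you put first, at 12 h
- the amount of target, in percent of the substrate charged of the flask you put last, at 12 h

At 8.00 h with 0.94 mM of free catalyst, north-east reads 27.0% of target, which is 0.137 of a decade. So the decade dose of north-east, the product of c(free catalyst) and time that takes the unconverted substrate down by a factor 10, reads 55.0 mM·h. The reading at 4.00 h gives 55.3 mM·h, so on these two readings I take the rate as following the substrate left. That it also follows c(free catalyst) is my guess, and temperature is outside the reckoning, so I commit to one flask. Oak has the catalyst and temperature of north-east and nearly its substrate. Its 0.94 mM for 12 h comes to 0.205 of a decade, which gives 37.6% of target.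

The forecast, which says “Temperature is a guess”, gives maple > larch > elm > cedar > oak > alder at 12 h and maple > larch > elm > cedar > oak > alder at 2.5 h, with 97% first and 25% last. The flasks give maple > larch > elm > cedar > oak > alder at 12 h and maple > larch > elm > cedar > oak > alder at 2.5 h, with 95.3% in maple and 33.4% in alder. Oak stands at 39.0%, which is 1.4 percentage points above my reckoning.

    substrate + free catalyst ⇌ catalyst intermediate A (K = 1.00 /M, k = 0.0340 /M/s, Ea = 53.0 kJ/mol, ΔH = −55.0 kJ/mol)
    catalyst intermediate A → catalyst intermediate B (k = 0.0510 /s, Ea = 82.0 kJ/mol)
    partner + catalyst intermediate B ⇌ catalyst intermediate C (K = 1.60 /M, k = 0.0370 /M/s, Ea = 65.0 kJ/mol, ΔH = −20.0 kJ/mol)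
    catalyst intermediate C ⇌ catalyst intermediate D (K = 11.0, k = 1.30 /s, Ea = 87.0 kJ/mol, ΔH = −43.0 kJ/mol)
    catalyst intermediate D → by-product + catalyst intermediate E (k = 6.30 /s, Ea = 72.0 kJ/mol)
    catalyst intermediate E → free catalyst + target (k = 4.30 /s, Ea = 80.0 kJ/mol)
    target → over-reaction product (k = 2.00 × 10⁻⁸ /s, Ea = 126 kJ/mol)
    2 catalyst intermediate A → spent catalyst (k = 0.00810 /M/s, Ea = 53.0 kJ/mol)
    (constants at 70 °C)

In alder at 5.55 h, catalyst intermediate A has a half-life of 0.84 min by its conversion into catalyst intermediate B, far shorter than the 12 h of the run. In alder at that time, the net making of catalyst intermediate A over its net using up stands at 1.00 and the same ratio for catalyst intermediate B at 1.00, a quasi-steady state. Read from the 33.4% of target in alder at 55 °C, the decade dose is 136 mM·h. For alder charged instead with 0.0050 M of free catalyst, that dose reckons to 63.7% of target, and this neighbouring flask gives 67.2%.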